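## Retrosynthetic overview
1. Wikstrol A comes from its hexabenzyl ether by one neutral hydrogenolysis. The two axial isomers are separated at the end.
2. Flavone ring C and the C-3/C-8'' bond come from one oxidative C–H/C–H coupling. An o-hydroxydibenzoylmethane (the open tautomer of a 2-hydroxyflavanone) couples with C-8–H of tri-O-benzylafzelechin, followed by hemiketal closure and dehydration. This mirrors the presumed branch point: closure by the 2'-OH gives wikstrols, and closure by the flavan 7-OH (benzylated here) gives daphnodorin benzofurans.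
3. The flavan pyran ring comes from a 2'-hydroxychalcone by reductive closure of O-1 on C-β to the flav-3-ene. 3-Hydroxylation anti to ring B follows, by enantioselective protoboration run as a kinetic resolution, and sets 2R,3S.
4. The chalcone and the dibenzoylmethane come from the same 4,6-di-O-benzylphloroacetophenone, combined with 4-benzyloxybenzaldehyde or 4-benzyloxybenzoyl chloride.
5. Ring order: the flavan pyran ring is formed first (step 3) and the flavone pyranone ring last (step 6).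

Assumption: the SMILES fixes only C-2'' (R) and C-3'' (S) and leaves the hindered C-3/C-8'' axis open; wikstrol A and wikstrol B differ only at this axis, so both form and wikstrol A is taken by preparative HPLC after step 7.

## Route

Step 1
Reactants: 1 2,4,6-trihydroxyacetophenone
Product: 2 1-[2,4-bis(benzyloxy)-6-hydroxyphenyl]ethan-1-one
Conditions: BnBr (2.05 equiv), K2CO3 (2.2 equiv), DMF, rt to 50 °C, 12 h
Reagents that add atoms: benzyl bromide, BrCc1ccccc1
Why: Williamson etherification; one ortho OH is locked in a strong hydrogen bond to the acetyl carbonyl and is the least nucleophilic, so two equivalents of BnBr stop at the diether, and no stereocentre is formed.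

Step 2
Reactants: 2 1-[2,4-bis(benzyloxy)-6-hydroxyphenyl]ethan-1-one, 3 4-(benzyloxy)benzaldehyde
Product: 4 (E)-1-[2,4-bis(benzyloxy)-6-hydroxyphenyl]-3-[4-(benzyloxy)phenyl]prop-2-en-1-one
Conditions: KOH (5 equiv, 50 % aq), EtOH/THF 2:1, rt, 36 h; then 1 M HCl to pH 4
Reagents that add atoms: none
Why: Claisen–Schmidt aldol condensation; E1cB loss of water gives only the conjugated E-enone, and the phenoxide keeps the chalcone open under base.

Step 3
Reactants: 4 (E)-1-[2,4-bis(benzyloxy)-6-hydroxyphenyl]-3-[4-(benzyloxy)phenyl]prop-2-en-1-one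
Product: 7 racemic 5,7-bis(benzyloxy)-2-[4-(benzyloxy)phenyl]-2H-chromene (flav-3-ene), via allylic alcohol 5 (not isolated), via ortho-quinone methide 6 (not isolated)
Conditions: NaBH4 (2 equiv), THF/EtOH 1:1, reflux, 12 h
Reagents that add atoms: none
Why: Reductive cyclisation of a 2'-hydroxychalcone: 1,2-hydride reduction gives 5, its phenoxide expels the doubly activated benzylic oxygen to give 6, and oxa-6π electrocyclisation forms the same O-1/C-2 bond that the chalcone-to-flavanone closure makes in the plant; C-2 arises racemic and is sorted in step 4.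

Step 4
Reactants: 7 racemic 5,7-bis(benzyloxy)-2-[4-(benzyloxy)phenyl]-2H-chromene
Product: 9 (2R,3S)-5,7-bis(benzyloxy)-2-[4-(benzyloxy)phenyl]-3,4-dihydro-2H-chromen-3-ol (5,7,4'-tri-O-benzyl-(+)-afzelechin; at most 50 %), via 3-boronate 8 (not isolated)
Conditions: CuCl (5 mol %), (R,R)-Ph-BPE (6 mol %), NaOt-Bu (10 mol %), B2pin2 (0.55 equiv), MeOH (2 equiv), THF, 0 °C to rt; then NaBO3·4H2O (3 equiv), THF/H2O, rt
Reagents that add atoms: NaBO3·4H2O (sodium perborate), [Na+].[O-]OB=O (the oxygen of the 3-OH); bis(pinacolato)diboron, CC1(C)OB(OC1(C)C)B1OC(C)(C)C(C)(C)O1 (its Bpin stays only in 8)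
Why: Copper-catalysed enantioselective protoboration of a styrene-type alkene run as a kinetic resolution: the chiral copper boryl adds syn across C3=C4 with boron on C-3 (copper takes benzylic C-4) and anti to the 2-aryl group, only (S)-7 fits the ligand pocket so (R)-7 is recovered, MeOH protonates C-4, and the stereoretentive perborate oxidation turns C–B into C–OH, which fixes 2R,3S (2,3-trans).

Step 5
Reactants: 2 1-[2,4-bis(benzyloxy)-6-hydroxyphenyl]ethan-1-one, 10 4-(benzyloxy)benzoyl chloride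
Product: 12 1-[2,4-bis(benzyloxy)-6-hydroxyphenyl]-3-[4-(benzyloxy)phenyl]propane-1,3-dione, via dilithium dianion 11 (not isolated)
Conditions: LiN(SiMe3)2 (3.3 equiv), THF, −78 °C, 1 h; 10 (1.05 equiv), −78 °C to rt; then 1 M HCl
Reagents that add atoms: LiN(SiMe3)2, [Li+].C[Si](C)(C)[N-][Si](C)(C)C (its lithium stays only in 11)
Why: Direct C-aroylation of the phenoxide–enolate (a one-pot Baker–Venkataraman equivalent); any O-aroyl ester is carried to the same 1,3-diketone by the excess base, the third equivalent absorbs the acidic product, and no stereocentre is formed.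

Step 6
Reactants: 9 5,7,4'-tri-O-benzyl-(+)-afzelechin, 12 1-[2,4-bis(benzyloxy)-6-hydroxyphenyl]-3-[4-(benzyloxy)phenyl]propane-1,3-dione
Product: 15 5,7-bis(benzyloxy)-3-{(2R,3S)-5,7-bis(benzyloxy)-2-[4-(benzyloxy)phenyl]-3-hydroxy-3,4-dihydro-2H-chromen-8-yl}-2-[4-(benzyloxy)phenyl]-4H-chromen-4-one (both axial isomers), via triaryl diketone 13 (not isolated), via 2-hydroxyflavanone hemiketal 14 (not isolated)
Conditions: 12 (1.5 equiv), Mn(OAc)3·2H2O (3.3 equiv, in portions), AcOH/ClCH2CH2Cl 3:1, argon, 50 °C, 4 h; aqueous work-up, then crude with PPTS (0.2 equiv), toluene, 80 °C, 2 h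
Reagents that add atoms: none
Why: Proposed new method: Mn(OAc)3 binds the fully enolised diketone 12 and oxidises it by inner-sphere electron transfer to an electrophilic C-α radical, which adds to the most nucleophilic and least hindered arene position of 9 (C-8, flanked by the tied-back ring oxygen, the site of NBS bromination and flavan-4-yl cation capture); a second Mn(OAc)3 oxidises the cyclohexadienyl radical, proton loss gives 13, the free 2'-OH closes on the 4-benzyloxybenzoyl carbonyl to hemiketal 14, and loss of water gives the flavone, while the benzylated 7''-oxygen blocks the rival benzofuran closure; the closest known reaction types are trivalent-manganese oxidative radical aromatic substitution of malonates and 1,3-dicarbonyls on electron-rich arenes and heteroarenes, and the classical o-hydroxydibenzoylmethane cyclodehydration; no new stereocentre is formed, C-2''/C-3'' are untouched, and the axis forms as a mixture.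

Step 7
Reactants: 15 hexa-O-benzyl ether (both axial isomers)
Product: 16 wikstrol A, 5,7-dihydroxy-2-(4-hydroxyphenyl)-3-[(2R,3S)-3,5,7-trihydroxy-2-(4-hydroxyphenyl)-3,4-dihydro-2H-chromen-8-yl]-4H-chromen-4-one
Conditions: H2 (1 atm), Pd(OH)2/C (20 wt %), THF/MeOH 1:1, rt, 6 h; preparative C18 HPLC to separate the axial isomers
Reagents that add atoms: none
Why: Catalytic hydrogenolysis of six aryl benzyl ethers under neutral conditions leaves the tetrasubstituted flavone C2=C3, the flavan C-2–O bond and both stereocentres untouched, as in standard catechin debenzylations, and avoids base that could isomerise the flavone to an aroylbenzofuran through the freed 7''-OH.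

## Compound list
1 | 2,4,6-trihydroxyacetophenone | CC(=O)c1c(O)cc(O)cc1O | starting material
2 | 1-[2,4-bis(benzyloxy)-6-hydroxyphenyl]ethan-1-one | CC(=O)c1c(O)cc(OCc2ccccc2)cc1OCc1ccccc1 | intermediate
3 | 4-(benzyloxy)benzaldehyde | O=Cc1ccc(OCc2ccccc2)cc1 | starting material
4 | (E)-1-[2,4-bis(benzyloxy)-6-hydroxyphenyl]-3-[4-(benzyloxy)phenyl]prop-2-en-1-one | O=C(/C=C/c1ccc(OCc2ccccc2)cc1)c1c(O)cc(OCc2ccccc2)cc1OCc1ccccc1 | intermediate
5 | racemic (E)-1-[2,4-bis(benzyloxy)-6-hydroxyphenyl]-3-[4-(benzyloxy)phenyl]prop-2-en-1-ol (not isolated) | OC(/C=C/c1ccc(OCc2ccccc2)cc1)c1c(O)cc(OCc2ccccc2)cc1OCc1ccccc1 | intermediate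
6 | 3,5-bis(benzyloxy)-6-{3-[4-(benzyloxy)phenyl]prop-2-en-1-ylidene}cyclohexa-2,4-dien-1-one (not isolated) | O=C1C=C(OCc2ccccc2)C=C(OCc2ccccc2)C1=CC=Cc1ccc(OCc2ccccc2)cc1 | intermediate
7 | racemic 5,7-bis(benzyloxy)-2-[4-(benzyloxy)phenyl]-2H-chromene | C1(c2ccc(OCc3ccccc3)cc2)C=Cc2c(OCc3ccccc3)cc(OCc3ccccc3)cc2O1 | intermediate
8 | 2-{(2S,3S)-5,7-bis(benzyloxy)-2-[4-(benzyloxy)phenyl]-3,4-dihydro-2H-chromen-3-yl}-4,4,5,5-tetramethyl-1,3,2-dioxaborolane, 2,3-trans; the descriptors differ from 9 only through CIP ranking (not isolated) | c1c(OCc3ccccc3)cc(OCc3ccccc3)c2c1O[C@H](c1ccc(OCc3ccccc3)cc1)[C@@H](B1OC(C)(C)C(C)(C)O1)C2 | intermediate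
9 | (2R,3S)-5,7-bis(benzyloxy)-2-[4-(benzyloxy)phenyl]-3,4-dihydro-2H-chromen-3-ol | c1c(OCc3ccccc3)cc(OCc3ccccc3)c2c1O[C@H](c1ccc(OCc3ccccc3)cc1)[C@@H](O)C2 | intermediate
10 | 4-(benzyloxy)benzoyl chloride | O=C(Cl)c1ccc(OCc2ccccc2)cc1 | starting material
11 | dilithium 3,5-bis(benzyloxy)-2-(1-oxidoethenyl)phenolate (not isolated) | [Li+].[Li+].C=C([O-])c1c([O-])cc(OCc2ccccc2)cc1OCc1ccccc1 | intermediate
12 | 1-[2,4-bis(benzyloxy)-6-hydroxyphenyl]-3-[4-(benzyloxy)phenyl]propane-1,3-dione | O=C(CC(=O)c1ccc(OCc2ccccc2)cc1)c1c(O)cc(OCc2ccccc2)cc1OCc1ccccc1 | intermediate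
13 | 2-{(2R,3S)-5,7-bis(benzyloxy)-2-[4-(benzyloxy)phenyl]-3-hydroxy-3,4-dihydro-2H-chromen-8-yl}-1-[2,4-bis(benzyloxy)-6-hydroxyphenyl]-3-[4-(benzyloxy)phenyl]propane-1,3-dione, epimers at the central CH (not isolated) | O=C(c1ccc(OCc2ccccc2)cc1)C(C(=O)c1c(O)cc(OCc2ccccc2)cc1OCc1ccccc1)c1c(OCc3ccccc3)cc(OCc3ccccc3)c2c1O[C@H](c1ccc(OCc3ccccc3)cc1)[C@@H](O)C2 | intermediate
14 | 5,7-bis(benzyloxy)-3-{(2R,3S)-5,7-bis(benzyloxy)-2-[4-(benzyloxy)phenyl]-3-hydroxy-3,4-dihydro-2H-chromen-8-yl}-2-[4-(benzyloxy)phenyl]-2-hydroxy-2,3-dihydro-4H-chromen-4-one, mixture at C-2/C-3 (not isolated) | O=C1C(c2c(OCc3ccccc3)cc(OCc3ccccc3)c3c2O[C@H](c2ccc(OCc4ccccc4)cc2)[C@@H](O)C3)C(O)(c2ccc(OCc3ccccc3)cc2)Oc2cc(OCc3ccccc3)cc(OCc3ccccc3)c12 | intermediate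
15 | 5,7-bis(benzyloxy)-3-{(2R,3S)-5,7-bis(benzyloxy)-2-[4-(benzyloxy)phenyl]-3-hydroxy-3,4-dihydro-2H-chromen-8-yl}-2-[4-(benzyloxy)phenyl]-4H-chromen-4-one, both axial isomers | O=c1c(-c2c(OCc3ccccc3)cc(OCc3ccccc3)c3c2O[C@H](c2ccc(OCc4ccccc4)cc2)[C@@H](O)C3)c(-c2ccc(OCc3ccccc3)cc2)oc2cc(OCc3ccccc3)cc(OCc3ccccc3)c12 | intermediate
16 | wikstrol A | O=c1c(-c2c(O)cc(O)c3c2O[C@H](c2ccc(O)cc2)[C@@H](O)C3)c(-c2ccc(O)cc2)oc2cc(O)cc(O)c12 | target

## Step count and risks
Total steps: 7. Longest linear sequence: 6 (steps 1, 2, 3, 4, 6, 7). Step 5 is a one-step branch from 2.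

**Step 6 (highest risk).** Three failure modes are likely:
- The diketonyl radical may dimerise or be oxygenated at C-α faster than it adds to 9.
- Attack may leak to C-6.
- Mn(OAc)3 may oxidise C-4 of the flavan.

The fallback is a polar cross-coupling in which the flavone ring is closed first. It sets out from 9 and 12 and comes back at 15. NBS in CH2Cl2 at −40 °C brominates 9 at C-8 to give 8-bromo-tri-O-benzylafzelechin F1. Miyaura borylation (B2pin2, PdCl2(dppf), KOAc, dioxane, 90 °C) turns it into the 8-pinacolboronate F2. In parallel, 12 is cyclodehydrated (cat. H2SO4, AcOH, 90 °C) to tri-O-benzylapigenin F3. This is iodinated at C-3 (LiN(i-Pr)2, THF, −78 °C, then I2) to 3-iodo-tri-O-benzylapigenin F4. Suzuki–Miyaura coupling of the two partners (Pd(OAc)2, SPhos, K3PO4, toluene/H2O, 100 °C) gives 15.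

**Step 4.** Three failure modes are likely:
- Borylcupration of this very electron-rich styrene may be slow.
- The selectivity factor may be low.
- The ligand hand may be wrong. It must be checked on the first run by the positive sign of rotation of 9, and the (S,S) ligand is equally available.

The fallback replaces asymmetric catalysis by a classical resolution. It sets out from 7 and comes back at 9. Hydroboration–oxidation (BH3·SMe2, THF, then NaOH/H2O2) adds anti to the 2-aryl group and gives racemic trans-tri-O-benzylafzelechin F5. Esterification with (S)-2-methoxy-2-phenylacetic acid (DCC, DMAP, CH2Cl2) gives the (2R,3S) ester F6 and the (2S,3R) ester F7. These are separated by chromatography or crystallisation. Methanolysis of the (2R,3S) ester (K2CO3, MeOH/THF) returns 9.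

**Step 3.** Three failure modes are likely:
- 1,4-Reduction may compete.
- Hydride may capture 6 to give the o-cinnamylphenol.
- The flavene is air-sensitive, which may cost material.

The fallback closes the ring before any reduction, as the plant does. It sets out from 4 and comes back at 7. NaOAc in refluxing EtOH isomerises 4 by oxa-Michael addition to racemic tri-O-benzylnaringenin F8. NaBH4 (THF/MeOH, 0 °C) then gives the racemic 2,4-cis-flavan-4-ol F9. PPTS in toluene at 80 °C ionises the doubly activated C-4 alcohol, and loss of H-3 gives 7.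

## Further compounds
F1 | step 6 | (2R,3S)-5,7-bis(benzyloxy)-2-[4-(benzyloxy)phenyl]-8-bromo-3,4-dihydro-2H-chromen-3-ol | Brc1c(OCc3ccccc3)cc(OCc3ccccc3)c2c1O[C@H](c1ccc(OCc3ccccc3)cc1)[C@@H](O)C2
F2 | step 6 | (2R,3S)-5,7-bis(benzyloxy)-2-[4-(benzyloxy)phenyl]-8-(4,4,5,5-tetramethyl-1,3,2-dioxaborolan-2-yl)-3,4-dihydro-2H-chromen-3-ol | CC1(C)OB(OC1(C)C)c1c(OCc3ccccc3)cc(OCc3ccccc3)c2c1O[C@H](c1ccc(OCc3ccccc3)cc1)[C@@H](O)C2
F3 | step 6 | 5,7-bis(benzyloxy)-2-[4-(benzyloxy)phenyl]-4H-chromen-4-one | O=c1cc(-c2ccc(OCc3ccccc3)cc2)oc2cc(OCc3ccccc3)cc(OCc3ccccc3)c12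
F4 | step 6 | 5,7-bis(benzyloxy)-2-[4-(benzyloxy)phenyl]-3-iodo-4H-chromen-4-one | O=c1c(I)c(-c2ccc(OCc3ccccc3)cc2)oc2cc(OCc3ccccc3)cc(OCc3ccccc3)c12
F5 | step 4 | racemic 2,3-trans-5,7-bis(benzyloxy)-2-[4-(benzyloxy)phenyl]-3,4-dihydro-2H-chromen-3-ol (both enantiomers) | c1c(OCc3ccccc3)cc(OCc3ccccc3)c2c1O[C@H](c1ccc(OCc3ccccc3)cc1)[C@@H](O)C2.c1c(OCc3ccccc3)cc(OCc3ccccc3)c2c1O[C@@H](c1ccc(OCc3ccccc3)cc1)[C@H](O)C2
F6 | step 4 | (2R,3S)-5,7-bis(benzyloxy)-2-[4-(benzyloxy)phenyl]-3,4-dihydro-2H-chromen-3-yl (S)-2-methoxy-2-phenylacetate | c1c(OCc3ccccc3)cc(OCc3ccccc3)c2c1O[C@H](c1ccc(OCc3ccccc3)cc1)[C@@H](OC(=O)[C@@H](OC)c1ccccc1)C2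
F7 | step 4 | (2S,3R)-5,7-bis(benzyloxy)-2-[4-(benzyloxy)phenyl]-3,4-dihydro-2H-chromen-3-yl (S)-2-methoxy-2-phenylacetate | c1c(OCc3ccccc3)cc(OCc3ccccc3)c2c1O[C@@H](c1ccc(OCc3ccccc3)cc1)[C@H](OC(=O)[C@@H](OC)c1ccccc1)C2
F8 | step 3 | racemic 5,7-bis(benzyloxy)-2-[4-(benzyloxy)phenyl]-2,3-dihydro-4H-chromen-4-one | O=C1CC(c2ccc(OCc3ccccc3)cc2)Oc2cc(OCc3ccccc3)cc(OCc3ccccc3)c12
F9 | step 3 | racemic 2,4-cis-5,7-bis(benzyloxy)-2-[4-(benzyloxy)phenyl]-3,4-dihydro-2H-chromen-4-ol (both enantiomers) | O[C@H]1C[C@@H](c2ccc(OCc3ccccc3)cc2)Oc2cc(OCc3ccccc3)cc(OCc3ccccc3)c12.O[C@@H]1C[C@H](c2ccc(OCc3ccccc3)cc2)Oc2cc(OCc3ccccc3)cc(OCc3ccccc3)c12
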